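The numbers in the tables are simulated with constants of no real substance, noise included.

Percentage points of target per µM of added ligand were the unit I reckoned in, and the two earlier runs gave me one ledger to read it from. The flasks and the readings were these:

common to all: starting material 0.20 M; enzyme 0.01 mol%
- south-west: second substrate 2 equiv; added ligand 0.87 µM; run made earlier
- south-east: second substrate 2 equiv; added ligand 64 µM; run made earlier
- winter: second substrate 2.00 equiv; added ligand 1.0 µM; time 20 h
- midnight: second substrate 2.00 equiv; added ligand 3.0 µM; time 20 h
- dawn: second substrate 2.00 equiv; added ligand 8.0 µM; time 20 h
- spring: second substrate 2.00 equiv; added ligand 25 µM; time 20 h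
- noon: second substrate 2.00 equiv; added ligand 80 µM; time 20 h

| run | time / h | target / % |
|---|---|---|
| south-west | 5.00 | 19.5 |
| south-west | 10.0 | 36.2 |
| south-west | 15.0 | 50.3 |
| south-west | 20.0 | 64.1 |
| south-east | 5.00 | 18.9 |
| south-east | 10.0 | 33.0 |
| south-east | 15.0 | 44.8 |
| south-east | 20.0 | 57.5 |

(standard deviation of a reading: 1 percentage point)

- steps under discussion: starting material + enzyme <-> complex A; complex A -> enzyme + target; second substrate + enzyme <-> complex B; complex B -> enzyme + second product; enzyme + added ligand <-> idle complex
- "hardly changes" means that all values lie within two and a half points (for a concentration: within two and a half percent of the largest)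

- amount of target at the end, in percent of the starting material charged for winter, midnight, dawn, spring, noon, in this order
- the course of these numbers from the first flask to the last (hardly changes / rises all the way / falls all the way / falls, then rises / rises, then falls)

I kept my books on the starting material, the charge to which the readings of target refer. The second substrate had no entry, since its step makes second product and takes no starting material. At 20.0 h the books of the earlier runs read:

South-west run, ligand 0.87 µM: target 64.1%, unconverted (free or on the enzyme) 35.9%

South-east run, ligand 64 µM: target 57.5%, unconverted (free or on the enzyme) 42.5%

Each line closed at the full charge, so what the south-east run lacked in target it still held as unconverted: 6.6 percentage points over 63.1 µM more ligand. I called the ligand price the extra share of the charge left unconverted at that time per µM of ligand, 0.00105 /µM, which is 0.1 points for each 1.0 µM. It is a reading from a pair of readings, each with a scatter of 1 point. I took it as a straight line, and noon's 80 µM lay beyond the south-east charge, so that point was an extrapolation: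

target = 64.1% − price × (added ligand − 0.87 µM)

My row: 64.1%, 63.9%, 63.4%, 61.6%, 55.8%

The forecast, made from the same runs, gave 63.7%, 63.5%, 63%, 61.5%, 56.8%, a course that falls all the way. Its slope was 0.09 points per µM, on the ground “Its only effect is to stretch the time scale”. My numbers differ from it, and I drew my line through the raw end readings; my course was the same.

The flasks gave 62.9%, 62.6%, 62.1%, 60.2%, 54.9%, a course that falls all the way. In noon at 20.0 h, idle complex held 21.4% of the catalyst charged, beside 29.8% as enzyme.

    starting material + enzyme ⇌ complex A (K = 6.70 /M, k = 1.60 × 10⁶ /M/h)
    complex A → enzyme + target (k = 1100 /h)
    second substrate + enzyme ⇌ complex B (K = 3.10 /M, k = 1.80 × 10⁵ /M/h)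
    complex B → enzyme + second product (k = 510 /h)
    enzyme + added ligand ⇌ idle complex (K = 9800 /M, k = 3500 /M/h)

The ligand price on noon's 80 µM came to 8.4 points. Added back to noon's 54.9%, that made 63.3% for noon with the step to idle complex switched off, and that flask ended at 63.0%.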